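**Retrosynthetic overview**
1. Target ⇐ Wittig mono-methylenation of one of the two homotopic ketones of a C2-symmetric tetracyclic 8,14-diketone-3,21-diol.
2. Diketone ⇐ two-directional epoxide-initiated cation–olefin tetracyclization of an acyclic bis-epoxy bis(Z-silyl enol ether). On each side ring A (ring E) closes first (C4–C5 bond), then ring B (ring D) closes onto the enol ether (C9–C10 bond).
3. Bis(enol ether) ⇐ four-component coupling of two acylsilanes and two vinyllithiums (Brook rearrangement, I2 dimerisation), which forms the central C11–C12 bond.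
4. Acylsilane ⇐ lithium enolate of acetyltrimethylsilane + (S)-6,7-epoxygeranyl bromide.
5. Epoxide ⇐ geranyl acetate by organocatalytic Shi epoxidation; this is the only reagent-controlled stereocentre, and the other eight follow from it in the cyclization.

Assumption: vinyllithium is made in the reaction flask from commercial Sn(CH=CH2)4 and MeLi, and the ent-Shi ketone is a purchased catalyst.

**Step 1**
Reactants: 1 geranyl acetate
Product: 2 (S)-6,7-epoxygeranyl acetate
Conditions: ent-Shi ketone (L-fructose-derived 1,2:4,5-di-O-isopropylidene-β-L-erythro-2,3-hexodiulo-2,6-pyranose, 30 mol%), KHSO5 (as 2KHSO5·KHSO4·K2SO4, 1.4 equiv), K2CO3, Bu4NHSO4 (5 mol%), aq. Na2B4O7/Na2H2EDTA buffer (pH 10.5), MeCN–CH2(OMe)2, 0 °C, 2 h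
Reagents that add atoms: potassium peroxymonosulfate, [K+].[O-]S(=O)(=O)OO
Why: Shi asymmetric epoxidation: the chiral dioxirane attacks only the electron-rich 6,7-alkene (the 2,3-alkene is deactivated by the allylic acetate) through a spiro transition state, and the L-series ketone gives the (S)-epoxide that becomes C3/C21 of the target (expected about 90–94% ee).

**Step 2**
Reactants: 2 (S)-6,7-epoxygeranyl acetate
Product: 3 (S)-6,7-epoxygeraniol
Conditions: K2CO3 (0.2 equiv), MeOH, 0 °C → rt
Reagents that add atoms: none
Why: Base-catalysed transesterification (methanolysis) removes the acetate, and the trisubstituted epoxide is inert to cold methoxide.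

**Step 3**
Reactants: 3 (S)-6,7-epoxygeraniol
Product: 5 (S)-6,7-epoxygeranyl bromide, via allylic mesylate 4 (not isolated)
Conditions: MsCl, Et3N, THF, −40 °C; then LiBr, THF, −40 → 0 °C; used crude
Reagents that add atoms: lithium bromide, [Li+].[Br-]
Why: Mesylation followed by SN2 displacement with bromide at the primary allylic carbon keeps the E-alkene and the epoxide intact at low temperature.

**Step 4**
Reactants: 5 (S)-6,7-epoxygeranyl bromide; 6 acetyltrimethylsilane
Product: 8 epoxy acylsilane (4E)-7-[(2S)-3,3-dimethyloxiran-2-yl]-5-methyl-1-(trimethylsilyl)hept-4-en-1-one, via lithium enolate 7 (not isolated)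
Conditions: 6 (2 equiv), LiN(iPr)2 (2 equiv), THF, −78 °C; then 5 (1 equiv), DMPU, −78 → −40 °C
Reagents that add atoms: none
Why: Kinetic lithium enolate alkylation (SN2 on the allylic bromide) forms the C6–C7 bond; excess enolate suppresses dialkylation and the epoxide does not react with the enolate at these temperatures.

**Step 5**
Reactants: 8 epoxy acylsilane (2 equiv)
Product: 11 bis-epoxy bis(Z-trimethylsilyl enol ether) tetraene, via lithium alkoxide 9 (not isolated), via siloxyallyllithium 10 (not isolated)
Conditions: CH2=CHLi (1.05 equiv, from Sn(CH=CH2)4 + MeLi, Et2O, 0 °C), Et2O, −78 °C; THF, −78 → −40 °C; I2 (0.5 equiv), THF, −78 °C; cold pH 7 work-up, Et3N-deactivated silica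
Reagents that add atoms: vinyllithium, [Li]C=C
Why: Vinyllithium 1,2-addition and Brook rearrangement give the lithium-chelated (Z)-siloxyallyllithium, which iodine couples oxidatively at its unhindered terminal carbons (four-component coupling), forming C11–C12 and fixing both Z-enol ethers; pairing of 8 of about 92% ee raises the homochiral dimer to >99% ee, with about 8% meso diastereomer removed later.

**Step 6**
Reactants: 11 bis-epoxy bis(Z-trimethylsilyl enol ether) tetraene
Product: 12 C2-symmetric tetracyclic diketone diol (26,27-dinor-8,14-dioxo analogue of α-onocerin)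
Conditions: MeAlCl2 (3 equiv), CH2Cl2, −94 °C, 20 min; aq. NaHCO3; recrystallisation
Reagents that add atoms: none
Why: Proposed new method: a two-directional epoxide-initiated cation–olefin tetracyclization terminated by two silyl enol ethers, in which MeAlCl2 ionises each C4–O bond as the E-alkene attacks (ring A, ring E) and the tertiary cation is captured by the Z-enol ether through a chair–chair transition state (ring B, ring D), giving 3β-OH from the retained epoxide C–O bond, trans ring fusions from anti addition across the E-alkenes, and the equatorial C9/C13 chain from the Z-enol ether geometry, after which chloride from the aluminate removes Me3Si from each oxocarbenium to release the ketone; the closest known reactions are the MeAlCl2 epoxy-polyene cyclization ending in a single silyl enol ether and the two-directional tetracyclization ending in two allylsilanes, and the untested point is whether the first-formed silyloxocarbenium is desilylated faster than it is attacked by the second enol ether (five-ring Mukaiyama aldol), which excess Lewis acid (both epoxides ionise together), the labile Me3Si group and −94 °C are chosen to ensure.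

**Step 7**
Reactants: 12 tetracyclic diketone diol
Product: 13 26-nor-8-oxo-α-onocerin
Conditions: Ph3PCH3Br (0.9 equiv), KOtBu (0.9 equiv), THF, 0 → 60 °C; chromatography, recovered 12 recycled
Reagents that add atoms: methylenetriphenylphosphorane, C=P(c1ccccc1)(c1ccccc1)c1ccccc1
Why: Wittig methylenation with a deficit of ylide converts one of the two homotopic ketones, so a single mono-alkene forms in a statistical mixture (at best about 50% per pass) with recoverable 12 and the bis-alkene; no stereocentre is made and C9, α to the carbonyl, already holds its favoured equatorial chain.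

**Compound list**
1 | geranyl acetate, (2E)-3,7-dimethylocta-2,6-dien-1-yl acetate | CC(=O)OC/C=C(\C)CCC=C(C)C | starting material
2 | (S)-6,7-epoxygeranyl acetate, (2E)-5-[(2S)-3,3-dimethyloxiran-2-yl]-3-methylpent-2-en-1-yl acetate | CC(=O)OC/C=C(\C)CC[C@@H]1OC1(C)C | intermediate
3 | (S)-6,7-epoxygeraniol, (2E)-5-[(2S)-3,3-dimethyloxiran-2-yl]-3-methylpent-2-en-1-ol | OC/C=C(\C)CC[C@@H]1OC1(C)C | intermediate
4 | (S)-6,7-epoxygeranyl methanesulfonate | CS(=O)(=O)OC/C=C(\C)CC[C@@H]1OC1(C)C | intermediate (not isolated)
5 | (S)-6,7-epoxygeranyl bromide, (3S)-3-[(3E)-5-bromo-3-methylpent-3-en-1-yl]-2,2-dimethyloxirane | BrC/C=C(\C)CC[C@@H]1OC1(C)C | intermediate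
6 | acetyltrimethylsilane, 1-(trimethylsilyl)ethan-1-one | CC(=O)[Si](C)(C)C | starting material
7 | lithium 1-(trimethylsilyl)ethen-1-olate (enolate of 6) | C=C(O[Li])[Si](C)(C)C | intermediate (not isolated)
8 | (4E)-7-[(2S)-3,3-dimethyloxiran-2-yl]-5-methyl-1-(trimethylsilyl)hept-4-en-1-one | C[Si](C)(C)C(=O)CC/C=C(\C)CC[C@@H]1OC1(C)C | intermediate
9 | lithium (6E)-9-[(2S)-3,3-dimethyloxiran-2-yl]-7-methyl-3-(trimethylsilyl)nona-1,6-dien-3-olate (both epimers at the carbinol carbon) | C=CC(O[Li])([Si](C)(C)C)CC/C=C(\C)CC[C@@H]1OC1(C)C | intermediate (not isolated)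
10 | [(2Z,6E)-9-[(2S)-3,3-dimethyloxiran-2-yl]-7-methyl-3-(trimethylsilyloxy)nona-2,6-dien-1-yl]lithium | [Li]C/C=C(O[Si](C)(C)C)/CC/C=C(\C)CC[C@@H]1OC1(C)C | intermediate (not isolated)
11 | (3E,7Z,11Z,15E)-1,18-bis[(2S)-3,3-dimethyloxiran-2-yl]-3,16-dimethyl-7,12-bis(trimethylsilyloxy)octadeca-3,7,11,15-tetraene | CC1(C)O[C@H]1CC/C(C)=C/CC/C(O[Si](C)(C)C)=C/CC/C=C(O[Si](C)(C)C)/CC/C=C(\C)CC[C@@H]1OC1(C)C | intermediate
12 | 1,2-bis[(1R,4aR,6S,8aS)-6-hydroxy-5,5,8a-trimethyl-2-oxodecahydronaphthalen-1-yl]ethane (both halves 3β-OH, 5α-H, 9α-H, 10β-Me; trans-decalins) | O=C1CC[C@H]2C(C)(C)[C@@H](O)CC[C@]2(C)[C@H]1CC[C@H]1C(=O)CC[C@H]2C(C)(C)[C@@H](O)CC[C@]12C | intermediate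
13 | 26-nor-8-oxo-α-onocerin | C=C1CC[C@H]2C(C)(C)[C@@H](O)CC[C@]2(C)[C@H]1CC[C@H]1C(=O)CC[C@H]2C(C)(C)[C@@H](O)CC[C@]12C | target

**Totals**
Total step count: 7. Longest linear sequence: 7 (1 → 2 → 3 → 5 → 8 → 11 → 12 → 13).

**Three steps most likely to fail**

Step 6 (the proposed new step; risk: aldol cross-talk between the two halves or incomplete cyclization). The fallback uses known chemistry, sets out from 11 and comes back at 13. CsF and PhNTf2 in DME convert both silyl enol ethers, with retention of geometry, into the bis(enol triflate) F4. Pd(PPh3)4-catalysed Kumada coupling with Me3SiCH2MgCl gives the bis(allylsilane) F5. MeAlCl2 in CH2Cl2 at −94 °C then effects the known allylsilane-terminated two-directional tetracyclization to α-onocerin F6, in which no carbonyl electrophile is formed during the cascade. One equivalent of ozone (titrated CH2Cl2 solution, −78 °C, then Me2S) cleaves one of the two equivalent exocyclic alkenes to give 13; unreacted bis-alkene is recycled.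

Step 7 (risk: the statistical mono-olefination over-runs, or the hindered ketone enolises instead of reacting). The fallback sets out from 12 and comes back at 13, and replaces irreversible mono-olefination by reversible mono-protection. Ethylene glycol (1 equiv) with PPTS in benzene under water removal gives the mono-dioxolane F7. Recovered diketone and bis-ketal are re-equilibrated under the same conditions, so nothing is lost. Excess Ph3P=CH2 then methylenates the remaining ketone to the methylene ketal F8. PPTS in wet acetone releases the ketone to give 13 without isomerising the exocyclic alkene.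

Step 4 (risk: self-condensation or dialkylation of the acylsilane enolate). The fallback sets out from 6 and 5 and comes back at 8, and switches to metalloenamine alkylation. Compound 6 is condensed with cyclohexylamine over molecular sieves to the N-cyclohexylimine F1. LiN(iPr)2 in THF gives the lithium aza-enolate F2, which is mono-alkylated by 5 at −78 °C to the imine F3. Buffered hydrolysis (aq. AcOH/NaOAc, pentane, 0 °C) gives 8.

**Further compounds**
F1 | step 4 | N-cyclohexyl-1-(trimethylsilyl)ethan-1-imine | CC(=NC1CCCCC1)[Si](C)(C)C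
F2 | step 4 | lithium cyclohexyl[1-(trimethylsilyl)ethenyl]amide (aza-enolate of F1) | C=C(N([Li])C1CCCCC1)[Si](C)(C)C
F3 | step 4 | N-cyclohexyl imine of acylsilane 8 | C[Si](C)(C)C(=NC1CCCCC1)CC/C=C(\C)CC[C@@H]1OC1(C)C
F4 | step 6 | (3E,7Z,11Z,15E)-1,18-bis[(2S)-3,3-dimethyloxiran-2-yl]-3,16-dimethyloctadeca-3,7,11,15-tetraene-7,12-diyl bis(trifluoromethanesulfonate) | CC1(C)O[C@H]1CC/C(C)=C/CC/C(OS(=O)(=O)C(F)(F)F)=C/CC/C=C(OS(=O)(=O)C(F)(F)F)/CC/C=C(\C)CC[C@@H]1OC1(C)C
F5 | step 6 | (3E,7Z,11Z,15E)-1,18-bis[(2S)-3,3-dimethyloxiran-2-yl]-3,16-dimethyl-7,12-bis[(trimethylsilyl)methyl]octadeca-3,7,11,15-tetraene | CC1(C)O[C@H]1CC/C(C)=C/CC/C(C[Si](C)(C)C)=C/CC/C=C(C[Si](C)(C)C)/CC/C=C(\C)CC[C@@H]1OC1(C)C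
F6 | step 6 | α-onocerin | C=C1CC[C@H]2C(C)(C)[C@@H](O)CC[C@]2(C)[C@H]1CC[C@H]1C(=C)CC[C@H]2C(C)(C)[C@@H](O)CC[C@]12C
F7 | step 7 | mono(ethylene ketal) of diketone diol 12 | O=C1CC[C@H]2C(C)(C)[C@@H](O)CC[C@]2(C)[C@H]1CC[C@H]1C3(OCCO3)CC[C@H]2C(C)(C)[C@@H](O)CC[C@]12C
F8 | step 7 | ethylene ketal of 13 (8-methylene, 14-dioxolane) | C=C1CC[C@H]2C(C)(C)[C@@H](O)CC[C@]2(C)[C@H]1CC[C@H]1C3(OCCO3)CC[C@H]2C(C)(C)[C@@H](O)CC[C@]12C
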